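## Retrosynthetic overview

1. The target comes from its C3 silyl ether; that ester is cut at the ester C–O bond and, through a 1,2-shift, at C2–C3, into a methyl(silyloxyalkyl)ketene (from a light-driven Wolff rearrangement of an α-diazo ethyl ketone) and the hindered alcohol (4R,6R)-5-hydroxy-4,6-dimethylnonane-3,7-dione.
2. The diazoketone comes from an α-silyloxy γ-keto acid and diazoethane; the keto acid comes by oxidation of a 1,4-diol formed in a vinylogous aldol (C5–C6 bond) between the dienolate of 2-ethyl-3,5,6-trimethyl-4-pyranone and a butyrolactol.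
3. The lactol is derived from dimethyl (R)-malate: C3 is bought, C4 is set by Fráter–Seebach methylation; C5/C6 are then set by substrate control and C2 in the ketene capture.
4. The diketo alcohol comes from an anti-selective boron aldol of pentan-3-one with a ketal-masked α-methyl aldehyde made from the (R)-Roche ester, followed by unmasking.
5. Rings: the 4-pyranone is built first (pentan-3-one + two molecules of acetic acid) and carried intact; the dioxolane and the butyrolactone/lactol are temporary rings that are opened again.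

Assumption: diazoethane is used as a freshly distilled ethereal solution prepared beforehand by the standard nitrosourea procedure and is treated as a reagent; nothing in this route has been run, so selectivities quoted are expectations.

## Route

**Step 1**
Reactants: 1 pentan-3-one; 2 acetic acid (two molecules are built into the ring; the second is entered below)
Product: 3 2,3,5,6-tetramethyl-4H-pyran-4-one
Conditions: AcOH (3 equiv), polyphosphoric acid, 110 °C
Reagents that add atoms: acetic acid CC(=O)O (second molecule of 2)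
Why: Acid-promoted C-acetylation of the ketone at both α-carbons, each by one molecule of acetic acid, followed by cyclodehydration of the 3,5-dimethylheptane-2,4,6-trione (classical 4-pyranone synthesis in polyphosphoric acid; 1 + 2 AcOH → 3 + 3 H2O) builds the fully substituted ring in one operation; no stereocentre.

**Step 2**
Reactants: 3 2,3,5,6-tetramethyl-4H-pyran-4-one
Product: 5 2-ethyl-3,5,6-trimethyl-4H-pyran-4-one, via lithium 3,5,6-trimethyl-2-methylidene-2H-pyran-4-olate 4 (not isolated)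
Conditions: LiN(SiMe3)2 (1.05 equiv), THF, −78 °C; MeI, −78 → −30 °C
Reagents that add atoms: iodomethane CI
Why: Lateral deprotonation of a 2-methyl group gives the extended dienolate 4, which is C-methylated at the exocyclic carbon (vinylogous enolate alkylation), one equivalent of base stopping at the mono-ethyl stage; no stereocentre.

**Step 3**
Reactants: 6 methyl (R)-3-hydroxy-2-methylpropanoate
Product: 7 (R)-3-hydroxy-N-methoxy-N,2-dimethylpropanamide
Conditions: MeNH(OMe)·HCl, iPrMgCl, THF, −20 → 0 °C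
Reagents that add atoms: N,O-dimethylhydroxylamine hydrochloride CNOC.Cl
Why: Weinreb amidation of the ester by the chloromagnesium amide, the free hydroxyl being carried as its magnesium alkoxide; the bought (R) centre is not touched.

**Step 4**
Reactants: 7 (R)-3-hydroxy-N-methoxy-N,2-dimethylpropanamide
Product: 8 (R)-1-hydroxy-2-methylpentan-3-one
Conditions: EtMgBr (3 equiv), THF, 0 °C; aq. NH4Cl
Reagents that add atoms: ethylmagnesium bromide CC[Mg]Br
Why: Weinreb ketone synthesis, the chelated tetrahedral adduct collapsing to the ethyl ketone only on work-up; low temperature and neutral work-up keep the α-centre.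

**Step 5**
Reactants: 8 (R)-1-hydroxy-2-methylpentan-3-one
Product: 9 (R)-2-(2-ethyl-1,3-dioxolan-2-yl)propan-1-ol
Conditions: HOCH2CH2OH, HC(OEt)3, TsOH·H2O (cat.), CH2Cl2, 0 °C → rt; then K2CO3, MeOH
Reagents that add atoms: ethane-1,2-diol OCCO
Why: Acid-catalysed ketalisation with orthoformate as water scavenger masks the ketone so that the α-centre cannot enolise through a β-keto aldehyde after the next oxidation; configuration retained.

**Step 6**
Reactants: 9 (R)-2-(2-ethyl-1,3-dioxolan-2-yl)propan-1-ol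
Product: 10 (R)-2-(2-ethyl-1,3-dioxolan-2-yl)propanal
Conditions: Dess–Martin periodinane, pyridine, CH2Cl2, 0 °C → rt; used crude
Reagents that add atoms: none
Why: Buffered Dess–Martin oxidation of the primary alcohol gives the α-chiral aldehyde without epimerisation.

**Step 7**
Reactants: 1 pentan-3-one; 10 (R)-2-(2-ethyl-1,3-dioxolan-2-yl)propanal
Product: 12 (4R,5S,6R)-6-(2-ethyl-1,3-dioxolan-2-yl)-5-hydroxy-4-methylheptan-3-one, via dicyclohexyl[(E)-pent-2-en-3-yloxy]borane 11 (not isolated)
Conditions: 1, (c-C6H11)2BCl, Et3N, Et2O, 0 °C; 10, −78 → −20 °C; H2O2, MeOH, pH 7 buffer, 0 °C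
Reagents that add atoms: none
Why: Boron-mediated anti aldol in which the (E)-enol borinate 11 reacts through a Zimmerman–Traxler chair (new methyl anti to the hydroxyl) while Felkin–Anh attack anti to the bulky dioxolanyl group sets the carbinol syn to the bought methyl centre, so both methyl-bearing centres end up (R); the alternative syn/anti-Felkin combination converges on the same compound after step 8.

**Step 8**
Reactants: 12 (4R,5S,6R)-6-(2-ethyl-1,3-dioxolan-2-yl)-5-hydroxy-4-methylheptan-3-one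
Product: 13 (4R,6R)-5-hydroxy-4,6-dimethylnonane-3,7-dione
Conditions: 1 M aq. HCl, THF, rt
Reagents that add atoms: water O
Why: Mild acid hydrolysis of the dioxolane (ketal cleavage) unveils the second ethyl ketone, making the two arms identical so that the carbinol carbon is no longer a stereocentre while the two α-centres stay (R,R).

**Step 9**
Reactants: 14 dimethyl (R)-malate
Product: 16 dimethyl (2R,3S)-2-hydroxy-3-methylbutanedioate, via dilithium (2R)-1,4-dimethoxy-1-oxobut-3-ene-2,4-bis(olate) 15 (not isolated)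
Conditions: LiN(iPr)2 (2.2 equiv), THF, −78 → −20 °C; MeI, −78 → −10 °C; AcOH
Reagents that add atoms: iodomethane CI
Why: Fráter–Seebach alkylation, the chelated alkoxide–enolate 15 being methylated anti to the carbinol substituent (about 9:1, minor isomer removed by chromatography), so the future C4 is set by the bought C3 centre.

**Step 10**
Reactants: 16 dimethyl (2R,3S)-2-hydroxy-3-methylbutanedioate
Product: 18 (3S,4R)-4-hydroxy-3-methyloxolan-2-one, via methyl (2S,3R)-3,4-dihydroxy-2-methylbutanoate 17 (not isolated)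
Conditions: BH3·SMe2, NaBH4 (5 mol%), THF, rt; MeOH; TsOH·H2O (cat.), CH2Cl2, rt
Reagents that add atoms: none
Why: Hydroxyl-directed borane reduction takes only the ester next to the free hydroxyl, and the diol ester 17 lactonises under acid to the cis lactone; no stereocentre is touched.

**Step 11**
Reactants: 18 (3S,4R)-4-hydroxy-3-methyloxolan-2-one
Product: 19 (3S,4R)-4-[(tert-butyldimethylsilyl)oxy]-3-methyloxolan-2-one
Conditions: TBSCl, imidazole, DMF, rt
Reagents that add atoms: tert-butyldimethylsilyl chloride CC(C)(C)[Si](C)(C)Cl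
Why: Standard silylation of the secondary alcohol; this silyl ether later also directs the C2 protonation.

**Step 12**
Reactants: 19 (3S,4R)-4-[(tert-butyldimethylsilyl)oxy]-3-methyloxolan-2-one
Product: 20 (3S,4R)-4-[(tert-butyldimethylsilyl)oxy]-3-methyloxolan-2-ol (anomer mixture)
Conditions: iBu2AlH, CH2Cl2, −78 °C; aq. KNaC4H4O6
Reagents that add atoms: none
Why: Partial reduction of the lactone at −78 °C stops at the lactol, a masked C5 aldehyde that keeps the C1 oxygen free for later oxidation.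

**Step 13**
Reactants: 5 2-ethyl-3,5,6-trimethyl-4H-pyran-4-one; 20 (3S,4R)-4-[(tert-butyldimethylsilyl)oxy]-3-methyloxolan-2-ol
Product: 23 2-[(2R,3R,4R,5R)-5-[(tert-butyldimethylsilyl)oxy]-3,6-dihydroxy-4-methylhexan-2-yl]-3,5,6-trimethyl-4H-pyran-4-one, via (2Z)-2-ethylidene-3,5,6-trimethyl-4-[(trimethylsilyl)oxy]-2H-pyran 21 (not isolated), via lithium (2Z)-2-ethylidene-3,5,6-trimethyl-2H-pyran-4-olate 22 (not isolated)
Conditions: 5 (3 equiv), Me3SiOTf, Et3N, CH2Cl2, 0 °C → rt, pentane extraction; MeLi, THF, 0 °C; 20 pre-treated with LiN(SiMe3)2 (1 equiv), −78 → −50 °C; AcOH, −78 °C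
Reagents that add atoms: none
Why: Vinylogous aldol addition in which equilibrating silylation gives the more substituted ethylidene dienol ether 21 (direct deprotonation of 5 would attack the 6-methyl group), MeLi releases the regiodefined dienolate 22, and 22 adds through its exocyclic carbon to the ring-opened lactol with Felkin–Anh control from C4 (reinforced by the anti β-silyloxy group) and anti simple diastereoselection (open transition state, aldehyde chain anti to the pyranyl ring), which fixes C6 in the configuration that is (6S) in the target; the C5 carbinol is sacrificial.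

**Step 14**
Reactants: 23 2-[(2R,3R,4R,5R)-5-[(tert-butyldimethylsilyl)oxy]-3,6-dihydroxy-4-methylhexan-2-yl]-3,5,6-trimethyl-4H-pyran-4-one
Product: 24 (2R,3S,5S)-2-[(tert-butyldimethylsilyl)oxy]-3-methyl-4-oxo-5-(3,5,6-trimethyl-4-oxo-4H-pyran-2-yl)hexanal
Conditions: (COCl)2, DMSO, CH2Cl2, −78 °C; iPr2NEt, −78 → −45 °C; pH 7 buffer, cold; used crude
Reagents that add atoms: none
Why: Swern oxidation activates both hydroxyls before base is added, so the 1,4-diol goes to the keto aldehyde instead of the lactone that stepwise oxidants give, and the hindered amine with a cold quench protects the C6 and C3 centres.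

**Step 15**
Reactants: 24 (2R,3S,5S)-2-[(tert-butyldimethylsilyl)oxy]-3-methyl-4-oxo-5-(3,5,6-trimethyl-4-oxo-4H-pyran-2-yl)hexanal
Product: 25 (2R,3S,5S)-2-[(tert-butyldimethylsilyl)oxy]-3-methyl-4-oxo-5-(3,5,6-trimethyl-4-oxo-4H-pyran-2-yl)hexanoic acid
Conditions: NaClO2, NaH2PO4, 2-methylbut-2-ene, tBuOH–H2O, 0 °C
Reagents that add atoms: sodium chlorite [Na+].[O-]Cl=O
Why: Pinnick oxidation converts the aldehyde to the acid at about pH 4 without touching the ketone, the pyranone or the epimerisable centres.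

**Step 16**
Reactants: 25 (2R,3S,5S)-2-[(tert-butyldimethylsilyl)oxy]-3-methyl-4-oxo-5-(3,5,6-trimethyl-4-oxo-4H-pyran-2-yl)hexanoic acid
Product: 27 2-[(2S,4S,5R)-5-[(tert-butyldimethylsilyl)oxy]-7-diazo-4-methyl-3,6-dioxooctan-2-yl]-3,5,6-trimethyl-4H-pyran-4-one, via mixed isobutyl carbonic anhydride 26 (not isolated)
Conditions: iBuOCOCl, N-methylmorpholine, THF, −20 °C; CH3CHN2, Et2O, −20 → 0 °C
Reagents that add atoms: diazoethane CC=[N+]=[N-]
Why: Acylation of diazoethane by the mixed anhydride (Arndt–Eistert-type diazoketone synthesis) under nearly neutral conditions; no stereocentre is touched.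

**Step 17**
Reactants: 27 2-[(2S,4S,5R)-5-[(tert-butyldimethylsilyl)oxy]-7-diazo-4-methyl-3,6-dioxooctan-2-yl]-3,5,6-trimethyl-4H-pyran-4-one; 13 (4R,6R)-5-hydroxy-4,6-dimethylnonane-3,7-dione
Product: 29 (4R,6R)-4,6-dimethyl-3,7-dioxononan-5-yl (2R,3R,4S,6S)-3-[(tert-butyldimethylsilyl)oxy]-2,4-dimethyl-5-oxo-6-(3,5,6-trimethyl-4-oxo-4H-pyran-2-yl)heptanoate, via silyloxy ketene 28 (not isolated)
Conditions: hν (405 nm LEDs), toluene, −78 °C; then 13 (1.5 equiv), 2-pyridone (10 mol%), −78 → −20 °C
Reagents that add atoms: none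
Why: Proposed new method: irradiation into the weak n→π* band of the diazoketone (a wavelength at which neither the pyranone nor the ketones absorb) triggers a Wolff rearrangement in which C3 migrates with retention to give the methyl(silyloxyalkyl)ketene 28, which is then captured by the hindered, base-sensitive alcohol 13 under neutral proton-shuttle catalysis by 2-pyridone, forming the fragment-joining ester bond, and the resulting enol ester is protonated at C2 in the A1,3-minimised conformer (C3–H eclipsing the enol double bond) on the face anti to the C3–C4 bond and syn to the silyloxy group, giving the 2,3-anti (2R) centre; the closest known chemistry is the photochemical Arndt–Eistert ester synthesis and the anti-selective low-temperature Wolff rearrangement of α-alkyl diazoketones derived from N-protected amino acids, and what is new is the control by an oxygen-bearing stereocentre, the near-stoichiometric use of a complex secondary alcohol and the proton-shuttle additive.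

**Step 18**
Reactants: 29 (4R,6R)-4,6-dimethyl-3,7-dioxononan-5-yl (2R,3R,4S,6S)-3-[(tert-butyldimethylsilyl)oxy]-2,4-dimethyl-5-oxo-6-(3,5,6-trimethyl-4-oxo-4H-pyran-2-yl)heptanoate
Product: 30 (4R,6R)-4,6-dimethyl-3,7-dioxononan-5-yl (2R,3R,4S,6S)-3-hydroxy-2,4-dimethyl-5-oxo-6-(3,5,6-trimethyl-4-oxo-4H-pyran-2-yl)heptanoate
Conditions: HF·pyridine, pyridine, THF, 0 °C → rt
Reagents that add atoms: none
Why: Buffered acidic fluoride desilylation frees the C3 hydroxyl without β-elimination of the β-acyloxy ketones and without epimerising C2 or C6.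

## Compound list

1 | pentan-3-one | CCC(=O)CC | starting material
2 | acetic acid | CC(=O)O | starting material
3 | 2,3,5,6-tetramethyl-4H-pyran-4-one | Cc1oc(C)c(C)c(=O)c1C | intermediate
4 | lithium 3,5,6-trimethyl-2-methylidene-2H-pyran-4-olate | [Li+].[O-]C1=C(C)C(=C)OC(C)=C1C | intermediate
5 | 2-ethyl-3,5,6-trimethyl-4H-pyran-4-one | CCc1oc(C)c(C)c(=O)c1C | intermediate
6 | methyl (R)-3-hydroxy-2-methylpropanoate | COC(=O)[C@H](C)CO | starting material
7 | (R)-3-hydroxy-N-methoxy-N,2-dimethylpropanamide | CON(C)C(=O)[C@H](C)CO | intermediate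
8 | (R)-1-hydroxy-2-methylpentan-3-one | CCC(=O)[C@H](C)CO | intermediate
9 | (R)-2-(2-ethyl-1,3-dioxolan-2-yl)propan-1-ol | CCC1(OCCO1)[C@H](C)CO | intermediate
10 | (R)-2-(2-ethyl-1,3-dioxolan-2-yl)propanal | CCC1(OCCO1)[C@H](C)C=O | intermediate
11 | dicyclohexyl[(E)-pent-2-en-3-yloxy]borane | C/C=C(/OB(C1CCCCC1)C1CCCCC1)CC | intermediate
12 | (4R,5S,6R)-6-(2-ethyl-1,3-dioxolan-2-yl)-5-hydroxy-4-methylheptan-3-one | CCC1(OCCO1)[C@H](C)[C@@H](O)[C@@H](C)C(=O)CC | intermediate
13 | (4R,6R)-5-hydroxy-4,6-dimethylnonane-3,7-dione | CCC(=O)[C@H](C)C(O)[C@@H](C)C(=O)CC | intermediate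
14 | dimethyl (R)-malate, i.e. dimethyl (2R)-2-hydroxybutanedioate | COC(=O)[C@H](O)CC(=O)OC | starting material
15 | dilithium (2R)-1,4-dimethoxy-1-oxobut-3-ene-2,4-bis(olate) | [Li+].[Li+].COC(=O)[C@H]([O-])C=C([O-])OC | intermediate
16 | dimethyl (2R,3S)-2-hydroxy-3-methylbutanedioate | COC(=O)[C@H](O)[C@H](C)C(=O)OC | intermediate
17 | methyl (2S,3R)-3,4-dihydroxy-2-methylbutanoate | OC[C@H](O)[C@H](C)C(=O)OC | intermediate
18 | (3S,4R)-4-hydroxy-3-methyloxolan-2-one (cis) | O1C[C@H](O)[C@H](C)C1=O | intermediate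
19 | (3S,4R)-4-[(tert-butyldimethylsilyl)oxy]-3-methyloxolan-2-one | O1C[C@H](O[Si](C)(C)C(C)(C)C)[C@H](C)C1=O | intermediate
20 | (3S,4R)-4-[(tert-butyldimethylsilyl)oxy]-3-methyloxolan-2-ol, anomer mixture | O1C[C@H](O[Si](C)(C)C(C)(C)C)[C@H](C)C1O | intermediate
21 | (2Z)-2-ethylidene-3,5,6-trimethyl-4-[(trimethylsilyl)oxy]-2H-pyran | C/C=C1\OC(C)=C(C)C(O[Si](C)(C)C)=C1C | intermediate
22 | lithium (2Z)-2-ethylidene-3,5,6-trimethyl-2H-pyran-4-olate | [Li+].C/C=C1\OC(C)=C(C)C([O-])=C1C | intermediate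
23 | 2-[(2R,3R,4R,5R)-5-[(tert-butyldimethylsilyl)oxy]-3,6-dihydroxy-4-methylhexan-2-yl]-3,5,6-trimethyl-4H-pyran-4-one | OC[C@H](O[Si](C)(C)C(C)(C)C)[C@H](C)[C@@H](O)[C@@H](C)c1oc(C)c(C)c(=O)c1C | intermediate
24 | (2R,3S,5S)-2-[(tert-butyldimethylsilyl)oxy]-3-methyl-4-oxo-5-(3,5,6-trimethyl-4-oxo-4H-pyran-2-yl)hexanal | O=C[C@H](O[Si](C)(C)C(C)(C)C)[C@H](C)C(=O)[C@@H](C)c1oc(C)c(C)c(=O)c1C | intermediate
25 | (2R,3S,5S)-2-[(tert-butyldimethylsilyl)oxy]-3-methyl-4-oxo-5-(3,5,6-trimethyl-4-oxo-4H-pyran-2-yl)hexanoic acid | OC(=O)[C@H](O[Si](C)(C)C(C)(C)C)[C@H](C)C(=O)[C@@H](C)c1oc(C)c(C)c(=O)c1C | intermediate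
26 | mixed isobutyl carbonic anhydride of acid 25 | CC(C)COC(=O)OC(=O)[C@H](O[Si](C)(C)C(C)(C)C)[C@H](C)C(=O)[C@@H](C)c1oc(C)c(C)c(=O)c1C | intermediate
27 | 2-[(2S,4S,5R)-5-[(tert-butyldimethylsilyl)oxy]-7-diazo-4-methyl-3,6-dioxooctan-2-yl]-3,5,6-trimethyl-4H-pyran-4-one | CC(=[N+]=[N-])C(=O)[C@H](O[Si](C)(C)C(C)(C)C)[C@H](C)C(=O)[C@@H](C)c1oc(C)c(C)c(=O)c1C | intermediate
28 | (3R,4S,6S)-3-[(tert-butyldimethylsilyl)oxy]-2,4-dimethyl-6-(3,5,6-trimethyl-4-oxo-4H-pyran-2-yl)hept-1-ene-1,5-dione (ketene) | O=C=C(C)[C@H](O[Si](C)(C)C(C)(C)C)[C@H](C)C(=O)[C@@H](C)c1oc(C)c(C)c(=O)c1C | intermediate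
29 | (4R,6R)-4,6-dimethyl-3,7-dioxononan-5-yl (2R,3R,4S,6S)-3-[(tert-butyldimethylsilyl)oxy]-2,4-dimethyl-5-oxo-6-(3,5,6-trimethyl-4-oxo-4H-pyran-2-yl)heptanoate | CCC(=O)[C@H](C)C(OC(=O)[C@H](C)[C@H](O[Si](C)(C)C(C)(C)C)[C@H](C)C(=O)[C@@H](C)c1oc(C)c(C)c(=O)c1C)[C@@H](C)C(=O)CC | intermediate
30 | (4R,6R)-4,6-dimethyl-3,7-dioxononan-5-yl (2R,3R,4S,6S)-3-hydroxy-2,4-dimethyl-5-oxo-6-(3,5,6-trimethyl-4-oxo-4H-pyran-2-yl)heptanoate | CCC(=O)[C@H](C)C(OC(=O)[C@H](C)[C@H](O)[C@H](C)C(=O)[C@@H](C)c1oc(C)c(C)c(=O)c1C)[C@@H](C)C(=O)CC | target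

## Step count and risks

Total step count: 18. Longest linear sequence: 10 steps (14 → 30, steps 9 to 18).

**Step 17 (proposed new step).** The capture of ketene 28 by the hindered alcohol may be slow, and the C2 selectivity is unproven. The fallback uses known chemistry and sets out from 27. Irradiation of 27 at 405 nm in THF–water at −20 °C (photochemical Arndt–Eistert homologation with water as the nucleophile) gives, after removal of the minor C2 epimer by chromatography, (2R,3R,4S,6S)-3-[(tert-butyldimethylsilyl)oxy]-2,4-dimethyl-5-oxo-6-(3,5,6-trimethyl-4-oxo-4H-pyran-2-yl)heptanoic acid F1. This acid is esterified with 13 by the Yamaguchi mixed-anhydride method (2,4,6-trichlorobenzoyl chloride, Et3N, then DMAP in toluene, kept cold and short to limit epimerisation). The route is rejoined at 29.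

**Step 13.** The C6 centre depends on two selectivities in series (Felkin–Anh and anti), on clean regiocontrol in forming 21, and on avoiding silyl migration in the dialkoxide. The fallback sets out from 19 (with dienolate 22 made from 5 as before). Claisen-type ring-opening acylation of lactone 19 by 22 (2.2 equiv, THF, −78 °C) gives 2-[(4S,5R)-5-[(tert-butyldimethylsilyl)oxy]-6-hydroxy-4-methyl-3-oxohexan-2-yl]-3,5,6-trimethyl-4H-pyran-4-one F2 as a mixture of epimers at the pyranyl-bearing carbon. Oxidation of its primary alcohol with TEMPO and PhI(OAc)2 in aqueous MeCN gives 25 together with its epimer (2R,3S,5R)-2-[(tert-butyldimethylsilyl)oxy]-3-methyl-4-oxo-5-(3,5,6-trimethyl-4-oxo-4H-pyran-2-yl)hexanoic acid F3. The two acids are separated by preparative HPLC and F3 is recycled by equilibration with catalytic DBU. The route is rejoined at 25.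

**Step 14.** The double Swern oxidation exposes the acidic C6–H and the α-silyloxy aldehyde to amine base, and the keto aldehyde can cyclise. The fallback sets out from 23 and oxidises the two alcohols one at a time. Selective silylation of the primary hydroxyl (Et3SiCl, imidazole, −20 °C) gives 2-[(2R,3R,4R,5R)-5-[(tert-butyldimethylsilyl)oxy]-3-hydroxy-4-methyl-6-[(triethylsilyl)oxy]hexan-2-yl]-3,5,6-trimethyl-4H-pyran-4-one F4. Dess–Martin oxidation of the secondary alcohol gives 2-[(2S,4S,5R)-5-[(tert-butyldimethylsilyl)oxy]-4-methyl-3-oxo-6-[(triethylsilyl)oxy]hexan-2-yl]-3,5,6-trimethyl-4H-pyran-4-one F5. Removal of the triethylsilyl group (PPTS, MeOH, 0 °C) gives 2-[(2S,4S,5R)-5-[(tert-butyldimethylsilyl)oxy]-6-hydroxy-4-methyl-3-oxohexan-2-yl]-3,5,6-trimethyl-4H-pyran-4-one F6. Oxidation with TEMPO and PhI(OAc)2 in aqueous MeCN takes F6 directly to the acid, and the route is rejoined at 25.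

## Further compounds

F1 | step 17 | (2R,3R,4S,6S)-3-[(tert-butyldimethylsilyl)oxy]-2,4-dimethyl-5-oxo-6-(3,5,6-trimethyl-4-oxo-4H-pyran-2-yl)heptanoic acid | OC(=O)[C@H](C)[C@H](O[Si](C)(C)C(C)(C)C)[C@H](C)C(=O)[C@@H](C)c1oc(C)c(C)c(=O)c1C
F2 | step 13 | 2-[(4S,5R)-5-[(tert-butyldimethylsilyl)oxy]-6-hydroxy-4-methyl-3-oxohexan-2-yl]-3,5,6-trimethyl-4H-pyran-4-one (both epimers at C2 of the hexanyl chain) | OC[C@H](O[Si](C)(C)C(C)(C)C)[C@H](C)C(=O)C(C)c1oc(C)c(C)c(=O)c1C
F3 | step 13 | (2R,3S,5R)-2-[(tert-butyldimethylsilyl)oxy]-3-methyl-4-oxo-5-(3,5,6-trimethyl-4-oxo-4H-pyran-2-yl)hexanoic acid | OC(=O)[C@H](O[Si](C)(C)C(C)(C)C)[C@H](C)C(=O)[C@H](C)c1oc(C)c(C)c(=O)c1C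
F4 | step 14 | 2-[(2R,3R,4R,5R)-5-[(tert-butyldimethylsilyl)oxy]-3-hydroxy-4-methyl-6-[(triethylsilyl)oxy]hexan-2-yl]-3,5,6-trimethyl-4H-pyran-4-one | CC[Si](CC)(CC)OC[C@H](O[Si](C)(C)C(C)(C)C)[C@H](C)[C@@H](O)[C@@H](C)c1oc(C)c(C)c(=O)c1C
F5 | step 14 | 2-[(2S,4S,5R)-5-[(tert-butyldimethylsilyl)oxy]-4-methyl-3-oxo-6-[(triethylsilyl)oxy]hexan-2-yl]-3,5,6-trimethyl-4H-pyran-4-one | CC[Si](CC)(CC)OC[C@H](O[Si](C)(C)C(C)(C)C)[C@H](C)C(=O)[C@@H](C)c1oc(C)c(C)c(=O)c1C
F6 | step 14 | 2-[(2S,4S,5R)-5-[(tert-butyldimethylsilyl)oxy]-6-hydroxy-4-methyl-3-oxohexan-2-yl]-3,5,6-trimethyl-4H-pyran-4-one | OC[C@H](O[Si](C)(C)C(C)(C)C)[C@H](C)C(=O)[C@@H](C)c1oc(C)c(C)c(=O)c1C
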